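**Retrosynthetic overview**

- Feature: in the benzene ring (C1 side chain, C2 and C3 Br, C4 and C5 OH, C6 H) the brominated carbon C3 lies between oxygenated C4 and brominated C2. This is the carbon a dibromocarbene delivers into the C=C bond of a 2-bromo silyl enol ether of a cyclopentanone.
- Target ⇒ aliphatic O-sulfation and ester reduction ⇒ catechol arylacetate ⇒ tautomerisation of a cyclohexene-4,5-dione ⇒ α′-oxygenation of a 2,3-dibromo-4-oxocyclohexenyl acetate.
- Key disconnection: C2–C3 and C3–C4 by one-carbon ring expansion (CBr2 into the bromo silyl enol ether of a cyclopentene) ⇒ Mukaiyama–Michael union of 2-bromocyclopentenone with a ketene silyl acetal (C1–CH2 bond).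
- Ring order: the five-membered ring is bought, the only ring of the target is made six-membered in the ring expansion and aromatised three steps later.

Key step: step 2

Assumption: the target is made as the free hydrogen sulfate monoester as drawn. Every chiral intermediate is racemic, which is of no consequence because all sp3 stereocentres are erased on aromatisation in step 5.

**Route**

Step 1
Reactants: 1 2-bromocyclopent-2-en-1-one; 2 1-(tert-butyldimethylsilyloxy)-1-methoxyethene
Product: 3 methyl 2-[2-bromo-3-(tert-butyldimethylsilyloxy)cyclopent-2-en-1-yl]acetate (racemic)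
Conditions: TBSOTf (10 mol %), CH2Cl2, −78 °C; Et3N quench
Reagents that add atoms: none
Why: Mukaiyama–Michael addition in which the silyl triflate activates the enone, the ketene silyl acetal attacks the unsubstituted β-carbon (1,2-attack being hindered by the α-bromine and the O-silyl group) and silyl transfer returns the catalyst while leaving the enolate oxygen silylated, so the tetrasubstituted bromo enol ether should form as a single regioisomer, its one stereocentre being racemic and needing no control.

Step 2
Reactants: 3 methyl 2-[2-bromo-3-(tert-butyldimethylsilyloxy)cyclopent-2-en-1-yl]acetate; 4 bromoform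
Product: 6 methyl 2-(2,3-dibromo-4-oxocyclohex-2-en-1-yl)acetate (racemic), via tribromobicyclohexane silyl ether 5 (not isolated)
Conditions: KOtBu (2.5 equiv, added in portions to 3 and excess 4), pentane, −30 → 0 °C; filtration; toluene, 60 °C
Reagents that add atoms: none
Why: Dibromocarbene, formed by α-elimination from bromoform, should add as an electrophile to the only C=C bond of 3, the silyloxy-activated enol ether, to give the 1,6,6-tribromo-5-silyloxybicyclo[3.1.0]hexane 5. The closest known reaction type is the dihalocarbene cyclopropanation and ring expansion of cyclic silyl enol ethers to 2-halocycloalk-2-enones; the bromine on the enol ether carbon is an extra substituent that has not been tried on this substrate class and lowers the nucleophilicity of the alkene. The six-membered ring is closed by ring expansion, a thermally allowed two-electron disrotatory electrocyclic opening of the cyclopropane (cyclopropyl to allyl cation) in which the endo bromide on the carbene carbon ionises as the former C=C σ-bond breaks, after which bromide removes the silyl group from the oxocarbenium ion and leaves the ketone. The carbene carbon ends as C3 with its bromine, the bromine already present sits on C2, the ketone marks C4 and the acetate arm stays on C1. No lasting stereocentre is created: C1 is carried as a racemate and the two cyclopropane centres, set by addition anti to the acetate arm, are destroyed in the opening. The step needs the carbene to react at the enol ether only and a carbene-derived bromide to ionise; the silyloxy donor secures both, by making the alkene the one nucleophilic site and by placing the cationic charge on the oxygen-bearing carbon, and slow addition of base to excess bromoform keeps alkoxide away from the β-bromoenone.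

Step 3
Reactants: 6 methyl 2-(2,3-dibromo-4-oxocyclohex-2-en-1-yl)acetate
Product: 7 methyl 2-[2,3-dibromo-4-(trimethylsilyloxy)cyclohexa-2,4-dien-1-yl]acetate (racemic)
Conditions: TMSOTf, i-Pr2NEt, CH2Cl2, −78 → 0 °C; pentane extraction, used crude
Reagents that add atoms: trimethylsilyl trifluoromethanesulfonate, C[Si](C)(C)OS(=O)(=O)C(F)(F)F
Why: Soft enolisation, in which the O-silylated enone is deprotonated kinetically by the hindered, non-nucleophilic amine at the accessible α′-methylene (C5) and not at the tertiary γ-carbon flanked by bromine, should give the cross-conjugated 2-silyloxy-1,3-diene without touching the ester or the vinylic bromides.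

Step 4
Reactants: 7 methyl 2-[2,3-dibromo-4-(trimethylsilyloxy)cyclohexa-2,4-dien-1-yl]acetate
Product: 10 methyl 2-(2,3-dibromo-5-hydroxy-4-oxocyclohex-2-en-1-yl)acetate (racemic diastereomer mixture), via silyloxy epoxide 8 (not isolated), via silyloxy ketone 9 (not isolated)
Conditions: mCPBA, NaHCO3, CH2Cl2, −20 → 0 °C; then 1 M aq. HCl, THF, 0 °C
Reagents that add atoms: meta-chloroperoxybenzoic acid (mCPBA), O=C(OO)c1cccc(Cl)c1
Why: Rubottom oxidation, in which the peracid epoxidises the electron-rich enol ether C4=C5 bond in preference to the electron-poor dibromoalkene, the silyloxy epoxide opens with 1,4-silyl shift to the α′-silyloxy ketone and dilute acid removes the TMS group; the carbinol centre forms without control, which does not matter because both sp3 centres disappear in step 5.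

Step 5
Reactants: 10 methyl 2-(2,3-dibromo-5-hydroxy-4-oxocyclohex-2-en-1-yl)acetate
Product: 12 methyl 2-(2,3-dibromo-4,5-dihydroxyphenyl)acetate, via enedione 11 (not isolated)
Conditions: (COCl)2, DMSO, CH2Cl2, −78 °C; i-Pr2NEt, −78 → 0 °C; aq. NaH2PO4 then Na2S2O4 wash
Reagents that add atoms: none
Why: Swern oxidation of the acyloin should give the cyclohex-2-ene-4,5-dione, which enolises at C6 and shifts H-1 to become the aromatic catechol only after the activated-DMSO oxidant is spent, so the catechol is not over-oxidised (the dithionite wash returns any o-quinone).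

Step 6
Reactants: 12 methyl 2-(2,3-dibromo-4,5-dihydroxyphenyl)acetate
Product: 13 3,4-dibromo-5-(2-hydroxyethyl)benzene-1,2-diol
Conditions: LiBH4 (4 equiv), THF, 0 → 40 °C; 1 M aq. HCl, then MeOH co-evaporation
Reagents that add atoms: none
Why: Borohydride reduction of the methyl ester to the primary alcohol, in which the catechol is first tied up as a borate with loss of H2 and the aryl C–Br bonds are inert to LiBH4, followed by acidic work-up that frees the catechol.

Step 7
Reactants: 13 3,4-dibromo-5-(2-hydroxyethyl)benzene-1,2-diol
Product: 14 2-(2,3-dibromo-4,5-dihydroxyphenyl)ethyl hydrogen sulfate (target)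
Conditions: H2SO4 (1.0 equiv), DCC (5 equiv), DMF, 0 °C; filtration, C18 chromatography
Reagents that add atoms: sulfuric acid, OS(=O)(=O)O
Why: Carbodiimide-mediated sulfation, in which DCC and H2SO4 form an O-sulfo isourea that transfers SO3 to the primary alcohol, while under these acidic, base-free conditions the hydrogen-bonded, bromine-deactivated phenols are much poorer nucleophiles, so the aliphatic hydroxyl should be sulfated selectively.

**Compound list**

1 | 2-bromocyclopent-2-en-1-one | O=C1CCC=C1Br | starting material
2 | 1-(tert-butyldimethylsilyloxy)-1-methoxyethene | C=C(OC)O[Si](C)(C)C(C)(C)C | starting material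
3 | methyl 2-[2-bromo-3-(tert-butyldimethylsilyloxy)cyclopent-2-en-1-yl]acetate (racemic) | COC(=O)CC1CCC(O[Si](C)(C)C(C)(C)C)=C1Br | intermediate
4 | bromoform | BrC(Br)Br | starting material
5 | methyl 2-[1,6,6-tribromo-5-(tert-butyldimethylsilyloxy)bicyclo[3.1.0]hexan-2-yl]acetate (racemic; cis-fused, CBr2 bridge on the face opposite the acetate arm) | COC(=O)C[C@@H]1CC[C@@]2(O[Si](C)(C)C(C)(C)C)C(Br)(Br)[C@@]12Br | intermediate (not isolated)
6 | methyl 2-(2,3-dibromo-4-oxocyclohex-2-en-1-yl)acetate (racemic) | COC(=O)CC1CCC(=O)C(Br)=C1Br | intermediate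
7 | methyl 2-[2,3-dibromo-4-(trimethylsilyloxy)cyclohexa-2,4-dien-1-yl]acetate (racemic) | COC(=O)CC1CC=C(O[Si](C)(C)C)C(Br)=C1Br | intermediate
8 | methyl 2-[2,3-dibromo-1-(trimethylsilyloxy)-7-oxabicyclo[4.1.0]hept-2-en-4-yl]acetate (racemic diastereomer mixture) | COC(=O)CC1CC2OC2(O[Si](C)(C)C)C(Br)=C1Br | intermediate (not isolated)
9 | methyl 2-[2,3-dibromo-4-oxo-5-(trimethylsilyloxy)cyclohex-2-en-1-yl]acetate (racemic diastereomer mixture) | COC(=O)CC1CC(O[Si](C)(C)C)C(=O)C(Br)=C1Br | intermediate (not isolated)
10 | methyl 2-(2,3-dibromo-5-hydroxy-4-oxocyclohex-2-en-1-yl)acetate (racemic diastereomer mixture) | COC(=O)CC1CC(O)C(=O)C(Br)=C1Br | intermediate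
11 | methyl 2-(2,3-dibromo-4,5-dioxocyclohex-2-en-1-yl)acetate (racemic) | COC(=O)CC1CC(=O)C(=O)C(Br)=C1Br | intermediate (not isolated)
12 | methyl 2-(2,3-dibromo-4,5-dihydroxyphenyl)acetate | COC(=O)Cc1cc(O)c(O)c(Br)c1Br | intermediate
13 | 3,4-dibromo-5-(2-hydroxyethyl)benzene-1,2-diol | OCCc1cc(O)c(O)c(Br)c1Br | intermediate
14 | 2-(2,3-dibromo-4,5-dihydroxyphenyl)ethyl hydrogen sulfate | O=S(=O)(O)OCCc1cc(O)c(O)c(Br)c1Br | target

**Summary**

Total step count: 7. Longest linear sequence: 7 steps (1 or 2 → 14).

**Steps most likely to fail**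

Step 2. Carbene transfer to the tetrasubstituted enol ether may be sluggish because the vinylic bromine deactivates it, and alkoxide may attack the β-bromoenone at C2 (addition–elimination) as it is released. The fallback leaves the vinylic bromine out, uses the ring expansion in its well-established form, and brings in the C2 bromine last by electrophilic aromatic substitution. It sets out from ketene acetal 2 and comes back at catechol ester 12.
- Compound 2 is added under the conditions of step 1 to commercial cyclopent-2-en-1-one to give methyl 2-[3-(tert-butyldimethylsilyloxy)cyclopent-2-en-1-yl]acetate F1.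
- CHBr3/KOtBu in pentane should give, through methyl 2-[6,6-dibromo-5-(tert-butyldimethylsilyloxy)bicyclo[3.1.0]hexan-2-yl]acetate F2, the 2-bromoenone methyl 2-(3-bromo-4-oxocyclohex-2-en-1-yl)acetate F3.
- Under the conditions of steps 3 to 5, F3 is converted into methyl 2-[3-bromo-4-(trimethylsilyloxy)cyclohexa-2,4-dien-1-yl]acetate F4.
- mCPBA then gives, through methyl 2-[2-bromo-1-(trimethylsilyloxy)-7-oxabicyclo[4.1.0]hept-2-en-4-yl]acetate F5 and methyl 2-[3-bromo-4-oxo-5-(trimethylsilyloxy)cyclohex-2-en-1-yl]acetate F6, the acyloin methyl 2-(3-bromo-5-hydroxy-4-oxocyclohex-2-en-1-yl)acetate F7.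
- Swern oxidation gives, through methyl 2-(3-bromo-4,5-dioxocyclohex-2-en-1-yl)acetate F8, the catechol methyl 2-(3-bromo-4,5-dihydroxyphenyl)acetate F9.
- Bromination of F9 (Br2, 1 equiv, AcOH, rt) should occur para to the C5 hydroxyl, at the carbon between the side chain and the bromine, to give 12.

Step 7. A phenolic hydroxyl may be sulfated in competition, or more than one hydroxyl may react. The fallback protects the catechol as silyl ethers before the side chain is worked on. It sets out from catechol ester 12 and comes back at target 14.
- TBSCl/imidazole in DMF gives methyl 2-[2,3-dibromo-4,5-bis(tert-butyldimethylsilyloxy)phenyl]acetate F10.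
- DIBAL-H in CH2Cl2 at −78 °C gives 2-[2,3-dibromo-4,5-bis(tert-butyldimethylsilyloxy)phenyl]ethanol F11.
- SO3·pyridine in pyridine sulfates the only free hydroxyl to give 2-[2,3-dibromo-4,5-bis(tert-butyldimethylsilyloxy)phenyl]ethyl hydrogen sulfate F12 (handled as its pyridinium salt).
- KF in MeOH cleaves the two aryl silyl ethers, which the alkyl sulfate tolerates, and passage through an acidic ion-exchange resin gives 14.

Step 3. Deprotonation may occur at the γ-carbon (C1) to give the linear dienol ether, or the amine may attack the β-bromoenone, so that step 4 oxygenates the wrong carbon. The fallback oxygenates C5 directly through a manganese enolate. It sets out from enone 6 and comes back at acyloin 10, replacing steps 3 and 4.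
- Mn(OAc)3·2H2O in refluxing benzene, the established α′-acetoxylation of enones, gives methyl 2-(5-acetoxy-2,3-dibromo-4-oxocyclohex-2-en-1-yl)acetate F13.
- Acid-catalysed transesterification (TsOH, MeOH, 40 °C) removes the acetate without a nucleophilic base and gives 10.

**Further compounds**

F1 | step 2 | methyl 2-[3-(tert-butyldimethylsilyloxy)cyclopent-2-en-1-yl]acetate (racemic) | COC(=O)CC1CCC(O[Si](C)(C)C(C)(C)C)=C1
F2 | step 2 | methyl 2-[6,6-dibromo-5-(tert-butyldimethylsilyloxy)bicyclo[3.1.0]hexan-2-yl]acetate (racemic; CBr2 bridge anti to the acetate arm) | COC(=O)C[C@@H]1CC[C@@]2(O[Si](C)(C)C(C)(C)C)C(Br)(Br)[C@@H]12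
F3 | step 2 | methyl 2-(3-bromo-4-oxocyclohex-2-en-1-yl)acetate (racemic) | COC(=O)CC1CCC(=O)C(Br)=C1
F4 | step 2 | methyl 2-[3-bromo-4-(trimethylsilyloxy)cyclohexa-2,4-dien-1-yl]acetate (racemic) | COC(=O)CC1CC=C(O[Si](C)(C)C)C(Br)=C1
F5 | step 2 | methyl 2-[2-bromo-1-(trimethylsilyloxy)-7-oxabicyclo[4.1.0]hept-2-en-4-yl]acetate (racemic diastereomer mixture) | COC(=O)CC1CC2OC2(O[Si](C)(C)C)C(Br)=C1
F6 | step 2 | methyl 2-[3-bromo-4-oxo-5-(trimethylsilyloxy)cyclohex-2-en-1-yl]acetate (racemic diastereomer mixture) | COC(=O)CC1CC(O[Si](C)(C)C)C(=O)C(Br)=C1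
F7 | step 2 | methyl 2-(3-bromo-5-hydroxy-4-oxocyclohex-2-en-1-yl)acetate (racemic diastereomer mixture) | COC(=O)CC1CC(O)C(=O)C(Br)=C1
F8 | step 2 | methyl 2-(3-bromo-4,5-dioxocyclohex-2-en-1-yl)acetate (racemic) | COC(=O)CC1CC(=O)C(=O)C(Br)=C1
F9 | step 2 | methyl 2-(3-bromo-4,5-dihydroxyphenyl)acetate | COC(=O)Cc1cc(O)c(O)c(Br)c1
F10 | step 7 | methyl 2-[2,3-dibromo-4,5-bis(tert-butyldimethylsilyloxy)phenyl]acetate | COC(=O)Cc1cc(O[Si](C)(C)C(C)(C)C)c(O[Si](C)(C)C(C)(C)C)c(Br)c1Br
F11 | step 7 | 2-[2,3-dibromo-4,5-bis(tert-butyldimethylsilyloxy)phenyl]ethanol | OCCc1cc(O[Si](C)(C)C(C)(C)C)c(O[Si](C)(C)C(C)(C)C)c(Br)c1Br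
F12 | step 7 | 2-[2,3-dibromo-4,5-bis(tert-butyldimethylsilyloxy)phenyl]ethyl hydrogen sulfate | O=S(=O)(O)OCCc1cc(O[Si](C)(C)C(C)(C)C)c(O[Si](C)(C)C(C)(C)C)c(Br)c1Br
F13 | step 3 | methyl 2-(5-acetoxy-2,3-dibromo-4-oxocyclohex-2-en-1-yl)acetate (racemic diastereomer mixture) | COC(=O)CC1CC(OC(C)=O)C(=O)C(Br)=C1Br
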